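**Retrosynthetic overview**
1. Target ⇒ (global O-debenzylation) heptabenzyl ether ⇒ (C4–C8 interflavan bond, SN1 Friedel–Crafts) (2S,4S)-tri-O-benzylflavan-4-ol + tetra-O-benzyl-(+)-catechin (chiral pool).
2. Flavan-4-ol ⇒ (asymmetric transfer hydrogenation as kinetic resolution) racemic flavanone ⇒ (oxa-Michael closure of ring C) 2'-hydroxychalcone.
3. Key C–C bond: chalcone Cα–Cβ (later C3–C2 of the upper unit) ⇒ intermolecular crossed aldol (Claisen–Schmidt) condensation of the ring A acetophenone with the ring B aldehyde.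
4. Ring order: only ring C of the upper unit is built (step 4); all benzene rings and the lower chroman come from the starting materials.

Assumption: the SMILES is read as (2S,4R)-7,3',4'-trihydroxyflavan-(4β→8)-(+)-catechin, a 2,4-trans upper flavan on C8 of (2R,3S)-catechin; benzyl bromide and other simple reagents are treated as reagents, not numbered compounds.

**Route**

Step 1
Reactants: 1 2,4-dihydroxyacetophenone
Product: 2 1-[4-(benzyloxy)-2-hydroxyphenyl]ethan-1-one
Conditions: BnBr (1.05 equiv), K2CO3 (1.2 equiv), acetone, reflux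
Reagents that add atoms: benzyl bromide, BrCc1ccccc1
Why: Williamson ether synthesis; the 2-OH is hydrogen-bonded to the acetyl carbonyl and much less nucleophilic, so one equivalent of BnBr alkylates only the 4-OH.

Step 2
Reactants: 3 3,4-dihydroxybenzaldehyde
Product: 4 3,4-bis(benzyloxy)benzaldehyde
Conditions: BnBr (2.3 equiv), K2CO3 (3 equiv), DMF, 60 °C
Reagents that add atoms: benzyl bromide, BrCc1ccccc1
Why: Double Williamson etherification masks the oxidation-prone catechol for the basic aldol step, with benzyl groups that come off by hydrogenolysis at the end.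

Step 3
Reactants: 2 1-[4-(benzyloxy)-2-hydroxyphenyl]ethan-1-one; 4 3,4-bis(benzyloxy)benzaldehyde
Product: 6 (E)-1-[4-(benzyloxy)-2-hydroxyphenyl]-3-[3,4-bis(benzyloxy)phenyl]prop-2-en-1-one (2'-hydroxychalcone), via aldol adduct 5 (not isolated)
Conditions: KOH (50% aq, 10 equiv), EtOH/THF, rt, 48 h; then dilute aq HCl, 0 °C
Reagents that add atoms: none
Why: Claisen–Schmidt crossed aldol condensation: the enolate of methyl ketone 2 adds to the non-enolisable aldehyde 4 and the β-hydroxy ketone 5 loses water (E1cB) to give the conjugated (E)-enone, so no stereocentre remains.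

Step 4
Reactants: 6 (E)-2'-hydroxychalcone
Product: 7 racemic 7-(benzyloxy)-2-[3,4-bis(benzyloxy)phenyl]chroman-4-one (tri-O-benzyl flavanone)
Conditions: NaOAc (10 equiv), EtOH, reflux, 36 h; recovered 6 recycled
Reagents that add atoms: none
Why: Intramolecular oxa-Michael addition (6-endo-trig) of the 2'-phenoxide to the enone closes ring C of the upper unit, giving C2 as a racemate that is resolved in the next step.

Step 5
Reactants: 7 racemic tri-O-benzyl flavanone
Product: 8 (2S,4S)-7-(benzyloxy)-2-[3,4-bis(benzyloxy)phenyl]chroman-4-ol (2,4-cis)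
Conditions: RuCl(p-cymene)[(S,S)-TsDPEN] (2 mol %), HCO2H/Et3N (5:2), EtOAc, rt, stopped at about 50% conversion; silica separation from unreacted (R)-7
Reagents that add atoms: none
Why: Noyori–Ikariya asymmetric transfer hydrogenation run as a kinetic resolution: the (S,S)-catalyst forms 4S benzylic alcohols, which is the matched, cis-selective hydride delivery only for (2S)-7, so (2S,4S)-8 forms while (R)-7 stays behind and can be racemised (NaOAc, EtOH, reflux) and recycled.

Step 6
Reactants: 9 (+)-catechin, (2R,3S)-2-(3,4-dihydroxyphenyl)chromane-3,5,7-triol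
Product: 10 (2R,3S)-5,7-bis(benzyloxy)-2-[3,4-bis(benzyloxy)phenyl]chroman-3-ol (5,7,3',4'-tetra-O-benzylcatechin)
Conditions: BnBr (4.2 equiv), K2CO3 (4.5 equiv), DMF, 0 °C → rt, argon
Reagents that add atoms: benzyl bromide, BrCc1ccccc1
Why: Williamson etherification of the four acidic phenols in preference to the aliphatic 3-OH under carbonate base; C2 and C3 of the chiral-pool catechin are untouched at room temperature.

Step 7
Reactants: 8 (2S,4S)-tri-O-benzylflavan-4-ol; 10 tetra-O-benzylcatechin (3 equiv, excess recovered)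
Product: 12 (2R,3S)-5,7-bis(benzyloxy)-2-[3,4-bis(benzyloxy)phenyl]-8-{(2S,4R)-7-(benzyloxy)-2-[3,4-bis(benzyloxy)phenyl]chroman-4-yl}chroman-3-ol, via flavan-4-yl cation 11 (not isolated)
Conditions: TMSOTf (0.1 equiv), CH2Cl2, −78 → −30 °C; then Et3N; chromatography
Reagents that add atoms: none
Why: Acid-triggered SN1 Friedel–Crafts alkylation (the standard proanthocyanidin interflavan coupling): the 4-OH of 8 leaves as water to give cation 11, stabilised by the para 7-OBn and the ring oxygen, and C8 of 10 (the less hindered phloroglucinol position) attacks pseudo-axially on the half-chair, trans to the equatorial C2 aryl, which sets C4 as R (2,4-trans); the triflic acid formed from the silyl triflate and the released water keeps the catalysis going.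

Step 8
Reactants: 12 heptabenzyl ether
Product: 13 CNP0227165.4, (2R,3S)-2-(3,4-dihydroxyphenyl)-8-[(2S,4R)-2-(3,4-dihydroxyphenyl)-7-hydroxychroman-4-yl]chromane-3,5,7-triol
Conditions: H2 (1 atm), Pd(OH)2/C (20 wt %), THF/MeOH/H2O (20:1:1), rt; filtration; Sephadex LH-20
Reagents that add atoms: none
Why: Neutral hydrogenolysis of the seven aryl benzyl ethers at 1 atm leaves the cyclic benzylic C2–O bonds, the diarylmethine C4–H and all four stereocentres untouched.

**Compound list**
1 | 2,4-dihydroxyacetophenone | CC(=O)c1ccc(O)cc1O | starting material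
2 | 1-[4-(benzyloxy)-2-hydroxyphenyl]ethan-1-one | CC(=O)c1ccc(OCc2ccccc2)cc1O | intermediate
3 | 3,4-dihydroxybenzaldehyde | O=Cc1ccc(O)c(O)c1 | starting material
4 | 3,4-bis(benzyloxy)benzaldehyde | O=Cc1ccc(OCc2ccccc2)c(OCc2ccccc2)c1 | intermediate
5 | racemic 1-[4-(benzyloxy)-2-hydroxyphenyl]-3-[3,4-bis(benzyloxy)phenyl]-3-hydroxypropan-1-one (aldol adduct, not isolated) | O=C(CC(O)c1ccc(OCc2ccccc2)c(OCc2ccccc2)c1)c1ccc(OCc2ccccc2)cc1O | intermediate
6 | (E)-1-[4-(benzyloxy)-2-hydroxyphenyl]-3-[3,4-bis(benzyloxy)phenyl]prop-2-en-1-one | O=C(/C=C/c1ccc(OCc2ccccc2)c(OCc2ccccc2)c1)c1ccc(OCc2ccccc2)cc1O | intermediate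
7 | racemic 7-(benzyloxy)-2-[3,4-bis(benzyloxy)phenyl]chroman-4-one | O=C1CC(c2ccc(OCc3ccccc3)c(OCc3ccccc3)c2)Oc2cc(OCc3ccccc3)ccc21 | intermediate
8 | (2S,4S)-7-(benzyloxy)-2-[3,4-bis(benzyloxy)phenyl]chroman-4-ol | O(Cc1ccccc1)c1ccc2c(c1)O[C@H](c1ccc(OCc3ccccc3)c(OCc3ccccc3)c1)C[C@@H]2O | intermediate
9 | (+)-catechin, (2R,3S)-2-(3,4-dihydroxyphenyl)chromane-3,5,7-triol | Oc1cc(O)c2c(c1)O[C@H](c1ccc(O)c(O)c1)[C@@H](O)C2 | starting material
10 | (2R,3S)-5,7-bis(benzyloxy)-2-[3,4-bis(benzyloxy)phenyl]chroman-3-ol | O(Cc1ccccc1)c1cc(OCc3ccccc3)c2c(c1)O[C@H](c1ccc(OCc3ccccc3)c(OCc3ccccc3)c1)[C@@H](O)C2 | intermediate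
11 | (2S)-7-(benzyloxy)-2-[3,4-bis(benzyloxy)phenyl]chroman-4-ylium (C4 benzylic cation, not isolated) | O(Cc1ccccc1)c1ccc2c(c1)O[C@H](c1ccc(OCc3ccccc3)c(OCc3ccccc3)c1)C[CH+]2 | intermediate
12 | (2R,3S)-5,7-bis(benzyloxy)-2-[3,4-bis(benzyloxy)phenyl]-8-{(2S,4R)-7-(benzyloxy)-2-[3,4-bis(benzyloxy)phenyl]chroman-4-yl}chroman-3-ol | O(Cc1ccccc1)c1ccc2c(c1)O[C@H](c1ccc(OCc3ccccc3)c(OCc3ccccc3)c1)C[C@H]2c1c(OCc3ccccc3)cc(OCc3ccccc3)c2c1O[C@H](c1ccc(OCc3ccccc3)c(OCc3ccccc3)c1)[C@@H](O)C2 | intermediate
13 | CNP0227165.4, (2R,3S)-2-(3,4-dihydroxyphenyl)-8-[(2S,4R)-2-(3,4-dihydroxyphenyl)-7-hydroxychroman-4-yl]chromane-3,5,7-triol | Oc1ccc2c(c1)O[C@H](c1ccc(O)c(O)c1)C[C@H]2c1c(O)cc(O)c2c1O[C@H](c1ccc(O)c(O)c1)[C@@H](O)C2 | target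

**Totals**
Total step count: 8. Longest linear sequence: 6 steps (steps 1, 3, 4, 5, 7, 8, from compound 1).

**Three steps most likely to fail, each with a fallback**

Step 7 (interflavan coupling). Risks are elimination to the flav-3-ene, self-condensation of the cation, some C6 attack, and only moderate trans/cis selectivity at C4 (the trans preference rests on the axial-attack argument, not on a measured ratio). The fallback sets out from 8 (together with 9) and abandons protecting groups for the coupling. Hydrogenolysis of 8 (H2, Pd(OH)2/C, EtOAc, neutral, short contact) gives the free phenolic (2S,4S)-2-(3,4-dihydroxyphenyl)chromane-4,7-diol F1. F1 is then condensed with a five-fold excess of unprotected 9 in 0.1 molar aqueous HCl at rt, a biomimetic coupling through the para-quinone methide of ring A. Separation on Sephadex LH-20 gives the 4β→8 isomer, so this comes back to the route directly at 13 and step 8 is no longer needed.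

Step 5 (kinetic resolution). Risks are a low selectivity factor for this heavily benzylated substrate, or a matched sense opposite to that assumed (to be checked by chiral HPLC and optical rotation). The fallback sets out from 7 and moves the resolution to the coupling stage, using catechin as the chiral handle. NaBH4 (MeOH/THF, 0 °C) reduces 7 to racemic cis-7-(benzyloxy)-2-[3,4-bis(benzyloxy)phenyl]chroman-4-ol F2. F2 is coupled with 10 under the step 7 conditions; each enantiomeric cation is attacked trans to its own C2 aryl. This gives 12 and its (2R,4S)-upper-unit diastereomer F3, which are separated by chromatography or preparative HPLC. The route is rejoined at 12.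

Step 8 (global debenzylation). Risks are incomplete hydrogenolysis, reductive opening of a benzylic C2–O bond, and air oxidation of the free polyphenol during purification. The fallback sets out from 12 and removes the benzyl groups without hydrogen: BCl3 with pentamethylbenzene as cation scavenger, CH2Cl2, −78 °C, then MeOH quench. The 5-deoxy upper unit makes the interflavan bond comparatively acid-stable. The crude polyphenol is peracetylated (Ac2O, pyridine) to the octaacetate F4, which is purified on silica. Deacetylation (K2CO3, degassed MeOH, 0 °C, argon, then acidic ion-exchange resin) comes back to the route at 13.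

**Further compounds**
F1 | step 7 | (2S,4S)-2-(3,4-dihydroxyphenyl)chromane-4,7-diol | Oc1ccc2c(c1)O[C@H](c1ccc(O)c(O)c1)C[C@@H]2O
F2 | step 5 | racemic cis-7-(benzyloxy)-2-[3,4-bis(benzyloxy)phenyl]chroman-4-ol (both enantiomers written) | O(Cc1ccccc1)c1ccc2c(c1)O[C@H](c1ccc(OCc3ccccc3)c(OCc3ccccc3)c1)C[C@@H]2O.O(Cc1ccccc1)c1ccc2c(c1)O[C@@H](c1ccc(OCc3ccccc3)c(OCc3ccccc3)c1)C[C@H]2O
F3 | step 5 | (2R,3S)-5,7-bis(benzyloxy)-2-[3,4-bis(benzyloxy)phenyl]-8-{(2R,4S)-7-(benzyloxy)-2-[3,4-bis(benzyloxy)phenyl]chroman-4-yl}chroman-3-ol | O(Cc1ccccc1)c1ccc2c(c1)O[C@@H](c1ccc(OCc3ccccc3)c(OCc3ccccc3)c1)C[C@@H]2c1c(OCc3ccccc3)cc(OCc3ccccc3)c2c1O[C@H](c1ccc(OCc3ccccc3)c(OCc3ccccc3)c1)[C@@H](O)C2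
F4 | step 8 | octaacetate of 13, (2R,3S)-3,5,7-triacetoxy-2-(3,4-diacetoxyphenyl)-8-[(2S,4R)-7-acetoxy-2-(3,4-diacetoxyphenyl)chroman-4-yl]chromane | CC(=O)Oc1ccc2c(c1)O[C@H](c1ccc(OC(C)=O)c(OC(C)=O)c1)C[C@H]2c1c(OC(C)=O)cc(OC(C)=O)c2c1O[C@H](c1ccc(OC(C)=O)c(OC(C)=O)c1)[C@@H](OC(C)=O)C2
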